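The earlier runs and the new flask come from a simulation with constants of no real substance; noise was put on by code.

| setting | eta | zeta | flask |
|---|---|---|---|
| electrophile | 0.019 M | 0.019 M | 0.019 M |
| nucleophile | 0.038 M | 0.038 M | 0.0380 M |
| protic impurity | 0.95 mM | 1.9 mM | 0.950 mM |
| remark | the very flask that is asked about, followed so far | run made earlier |  |
| time |  |  | 50 min |

| run | time / min | electrophile / % | product / % |
|---|---|---|---|
| eta | 0.667 | 91 | 8 |
| eta | 2.00 | 65 | 28 |
| eta | 4.00 | 52 | 42 |
| eta | 5.00 | 49 | 50 |
| eta | 8.00 | 35 | 60 |
| eta | 10.0 | 30 | 67 |
| zeta | 1.50 | 74 | 21 |
| zeta | 2.50 | 65 | 29 |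
| zeta | 4.00 | 48 | 40 |
| zeta | 8.00 | 34 | 57 |
| zeta | 12.0 | 23 | 67 |
| zeta | 20.0 | 14 | 73 |

(scatter of a reading: 2 percentage points)

- the earlier runs do not show how much of nucleophile is bound; that part of a forecast is a guess

- part of the electrophile that has reacted at 50 min
- share of the unused nucleophile that is free and not bound as protonated nucleophile, at 50 min

**Budget first.** Start with one division: this flask holds 2.00 of nucleophile per electrophile charged, and that ratio n is the nucleophile budget. Take a budget of two as the zero of the scale. My guess, since the runs do not show binding, is that each product costs two nucleophiles, one built in and one bound as protonated nucleophile. With p the product as a fraction of the electrophile charge, the free share of unused nucleophile is then (n − 2p)/(n − p).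

**The slope.** With A the electrophile left as a fraction of its charge, and with the impurity set aside, p is 1 − A, so free nucleophile on this budget is twice the electrophile, and 1/A − 1 should climb roughly straight with time. The eta run, this same flask, reads 0.233 min⁻¹ at 10.0 min.

**The end.** Carried to 50 min, that leaves 7.89%, so 92.1% has reacted. If each impurity molecule takes one electrophile, 5.00% of the charge never becomes product. So p is 87.1%, and the free share is 22.8%.

**Weak link.** The doubling is the guess, so test it. In the eta run, the ordinary second-order slope with one nucleophile per product reads 0.0949 min⁻¹ at 4.00 min and 0.0773 min⁻¹ at 10.0 min. The doubled law reads 0.231 min⁻¹ and 0.233 min⁻¹, so I keep it.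

**The result.** The forecast gives 97% reacted and 93% free, a free share above mine, and says “it remains a guess”.

The flask gives 93.0% reacted and 21.5% free.

    electrophile + protic impurity → quenched substrate (k = 32.0 M⁻¹ min⁻¹)
    nucleophile + acid set free ⇌ protonated nucleophile, settled at all times (K = 1.90 × 10⁵ M⁻¹)
    electrophile + nucleophile → acid set free + product (k = 5.10 M⁻¹ min⁻¹)

At 50.0 min it holds 88.0% product beside 0.0167 M of protonated nucleophile. That product on budget 2.00 returns 21.4% free.

**Second flask.** A neighbour with 0.011 M of electrophile has budget 3.45, and its impurity charge comes to 8.64% of that electrophile. Counting that whole charge as lost and the rest as product, p is about 91.4%, and the free share is 64.0%. Computed, that neighbour gives 91.8% product and 63.8% free, with 0.41% left of electrophile, its limiting reagent.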